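Numbering: aldehyde half O1, C2, C3, C3a, C4–C7, C7a (benzene ring A, furan ring G, 4-hydroxyphenyl ring B on C2); other half O1', C2', C3', C3a', C4'–C7', C7a' (benzene ring C joined to C3 at C4', furan ring D, 4-hydroxyphenyl ring E on C2', 3,5-dihydroxyphenyl ring F on C3').
Enabling feature: ring C is a resorcinol with oxygen on C6' and C7a' and carbon substituents on the neighbouring C4' and C3a'. This is the pattern a 1,1-dialkoxy-3-silyloxybutadiene (C5'–C6'–C7'–C7a') leaves on an ynone C4'≡C3a' whose carbonyl carbon is C3'.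
Retrosynthesis: CHO from Br; ring D cut at O1'–C2' and C2'–C3' (ortho-quinone methide plus sulfonium benzylide); ring C cut at C4'–C5' and C3a'–C7a' (Diels–Alder); ynone cut at C3a'–C3'; alkyne carbon C3a' added to the C3 ester carbon; ring G cut at C2–C3 (carbene C–H insertion).
Forward order: ring G on the ring A bromide, then the C3 alkyne and the ynone, then ring C, then ring D, then formylation and demethylation.
Stereochemistry: C2 from the Rh2(S-PTTL)4-catalysed insertion and C3 by base equilibration to trans; C2' and C3' from an enantiopure sulfonium benzylide with trans ring closure.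

Key step: step 12

Assumption: Rh2(S-PTTL)4 is assumed to be the antipode that leads to 2R; if it induced the opposite sense, its mirror-image form would be used in the same step. Sulfide 27 (taken as purchasable) is used as the enantiomer that leads to 2'R,3'R.

Step 1
Reactants: 1 (5-bromo-2-hydroxyphenyl)acetic acid
Product: 2 methyl (5-bromo-2-hydroxyphenyl)acetate
Conditions: MeOH, H2SO4 (cat.), reflux
Reagents that add atoms: methanol, CO
Why: Fischer esterification in excess methanol; any benzofuran-2(3H)-one formed by lactonisation is reopened to the hydroxy ester by methanolysis.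

Step 2
Reactants: 2 methyl (5-bromo-2-hydroxyphenyl)acetate; 3 4-methoxybenzyl chloride
Product: 4 methyl {5-bromo-2-[(4-methoxybenzyl)oxy]phenyl}acetate
Conditions: K2CO3, NaI (cat.), DMF, rt → 50 °C
Reagents that add atoms: none
Why: Williamson ether synthesis; carbonate deprotonates only the phenol, and the phenoxide is alkylated on oxygen by the reactive benzylic chloride.

Step 3
Reactants: 4 methyl {5-bromo-2-[(4-methoxybenzyl)oxy]phenyl}acetate
Product: 5 methyl {5-bromo-2-[(4-methoxybenzyl)oxy]phenyl}(diazo)acetate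
Conditions: 4-AcNHC6H4SO2N3, DBU, MeCN, 0 °C → rt
Reagents that add atoms: 4-acetamidobenzenesulfonyl azide, CC(=O)Nc1ccc(cc1)S(=O)(=O)N=[N+]=[N-]
Why: Regitz diazo transfer to the methylene activated by the aryl and ester groups.

Step 4
Reactants: 5 methyl {5-bromo-2-[(4-methoxybenzyl)oxy]phenyl}(diazo)acetate
Product: 6 methyl (2R,3S)-5-bromo-2-(4-methoxyphenyl)-2,3-dihydro-1-benzofuran-3-carboxylate (cis)
Conditions: Rh2(S-PTTL)4 (1 mol %), toluene, −60 °C
Reagents that add atoms: none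
Why: Loss of N2 gives a rhodium carbene that inserts into the ether benzylic C–H, activated by oxygen and the 4-methoxyphenyl group (1,5-insertion, five-membered ring); the chiral N-phthaloyl-tert-leucinate ligands distinguish the two enantiotopic benzylic hydrogens and so fix C2 as R, and the compact insertion transition state places ester and aryl cis (C3 as S, corrected in step 5).

Step 5
Reactants: 6 methyl (2R,3S)-5-bromo-2-(4-methoxyphenyl)-2,3-dihydro-1-benzofuran-3-carboxylate
Product: 7 methyl (2R,3R)-5-bromo-2-(4-methoxyphenyl)-2,3-dihydro-1-benzofuran-3-carboxylate (trans)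
Conditions: NaOMe (0.3 equiv), MeOH, rt
Reagents that add atoms: none
Why: Reversible enolisation of the ester equilibrates C3 to the more stable trans isomer (3R) while C2 is untouched; ring opening of the enolate by β-elimination of the phenoxide would be a reverse 5-endo-trig process and is stereoelectronically disfavoured.

Step 6
Reactants: 7 methyl (2R,3R)-5-bromo-2-(4-methoxyphenyl)-2,3-dihydro-1-benzofuran-3-carboxylate
Product: 9 (2R,3R)-5-bromo-3-ethynyl-2-(4-methoxyphenyl)-2,3-dihydro-1-benzofuran, via 3-carbaldehyde 8 (not isolated)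
Conditions: i-Bu2AlH (1.2 equiv), CH2Cl2, −78 °C; then MeOH, K2CO3, dimethyl (1-diazo-2-oxopropyl)phosphonate, −78 °C → rt
Reagents that add atoms: dimethyl (1-diazo-2-oxopropyl)phosphonate, CC(=O)C(=[N+]=[N-])P(=O)(OC)OC
Why: i-Bu2AlH stops at the tetrahedral aluminium hemiacetal at −78 °C; methanol releases aldehyde 8, which undergoes Seyferth–Gilbert homologation with the Ohira–Bestmann reagent under mild carbonate base in the same flask; C2 is not acidic, and C3, if it enolises, returns to the favoured trans arrangement.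

Step 7
Reactants: 10 3,5-dimethoxybenzoyl chloride
Product: 11 3,5-dimethoxy-N-methoxy-N-methylbenzamide
Conditions: MeNH(OMe)·HCl, K2CO3, EtOAc/H2O, 0 °C → rt
Reagents that add atoms: N,O-dimethylhydroxylamine hydrochloride, CNOC.Cl
Why: Schotten–Baumann acylation of the hydroxylamine gives the Weinreb amide.

Step 8
Reactants: 9 (2R,3R)-5-bromo-3-ethynyl-2-(4-methoxyphenyl)-2,3-dihydro-1-benzofuran; 11 3,5-dimethoxy-N-methoxy-N-methylbenzamide
Product: 13 3-[(2R,3R)-5-bromo-2-(4-methoxyphenyl)-2,3-dihydro-1-benzofuran-3-yl]-1-(3,5-dimethoxyphenyl)prop-2-yn-1-one, via alkynylmagnesium bromide 12 (not isolated)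
Conditions: EtMgBr (1.05 equiv), THF, 0 °C → rt; then 11, 0 °C → rt; aq. NH4Cl
Reagents that add atoms: none
Why: EtMgBr deprotonates only the terminal alkyne (no halogen–magnesium exchange at the aryl bromide); the alkynyl Grignard adds to the Weinreb amide to give a chelated tetrahedral adduct that cannot add twice and releases the ynone only on the neutral quench, so the base-sensitive propargylic C3–H never meets the ynone under basic conditions.

Step 9
Reactants: 14 acetyl chloride; 15 1,1-dichloroethene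
Product: 17 4,4-dichlorobut-3-en-2-one, via 4,4,4-trichlorobutan-2-one 16 (not isolated)
Conditions: AlCl3, CH2Cl2, 0 °C → rt; H2O; distillation
Reagents that add atoms: none
Why: Friedel–Crafts-type acylation of the alkene by the acylium ion with chloride capture gives the β-trichloro ketone, which loses HCl on distillation to the conjugated dichlorovinyl ketone.

Step 10
Reactants: 17 4,4-dichlorobut-3-en-2-one
Product: 18 4,4-dimethoxybut-3-en-2-one
Conditions: NaOMe (2.1 equiv), MeOH, 0 °C → rt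
Reagents that add atoms: sodium methoxide, C[O-].[Na+]
Why: Two addition–elimination sequences (vinylogous acyl substitution) replace both vinylic chlorides by methoxide.

Step 11
Reactants: 18 4,4-dimethoxybut-3-en-2-one
Product: 19 1,1-dimethoxy-3-(trimethylsilyloxy)buta-1,3-diene
Conditions: Me3SiCl, Et3N, ZnCl2 (cat.), toluene, rt → 40 °C; filtration, distillation
Reagents that add atoms: chlorotrimethylsilane, C[Si](C)(C)Cl
Why: Soft enolisation of the methyl ketone and O-silylation give the cross-conjugated silyl enol ether, as in the standard preparation of 1-alkoxy-3-silyloxybutadienes.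

Step 12
Reactants: 13 3-[(2R,3R)-5-bromo-2-(4-methoxyphenyl)-2,3-dihydro-1-benzofuran-3-yl]-1-(3,5-dimethoxyphenyl)prop-2-yn-1-one; 19 1,1-dimethoxy-3-(trimethylsilyloxy)buta-1,3-diene
Product: 22 {2-[(2R,3R)-5-bromo-2-(4-methoxyphenyl)-2,3-dihydro-1-benzofuran-3-yl]-4-hydroxy-6-methoxyphenyl}(3,5-dimethoxyphenyl)methanone, via cyclohexadiene cycloadduct 20 (not isolated), via aryl trimethylsilyl ether 21 (not isolated)
Conditions: 19 (2 equiv), toluene, 80 °C; then 0.5 M HCl, THF, rt
Reagents that add atoms: none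
Why: The nucleophilic CH2 terminus of the silyl enol ether (future C5') bonds to the ynone β-carbon C4' while the ketene acetal carbon (future C7a') bonds to the α-carbon C3a', a strongly polarised and possibly asynchronous (4+2) cycloaddition that closes the six-membered ring as 1,4-cyclohexadiene 20. 1,4-Elimination of methanol across C7a'/C5' aromatises it to silyl ether 21, and dilute acid frees the C6' phenol. The closest known reaction type is the Diels–Alder/aromatisation of 1,1-dialkoxy-3-silyloxybutadienes with acetylenic ketones and esters, which gives 2-acyl-5-hydroxyanisoles. Ring C is thus closed by an intermolecular cycloaddition that forms C4'–C5' and C3a'–C7a' in one operation; no stereocentre is created, and C2 and C3 are untouched because no base is present to remove the propargylic C3–H. The only selectivity needed is regiochemical and is secured by the matched polarity of the partners: the diene terminus with the largest HOMO coefficient meets the ynone β-carbon, so the aroyl group ends between C4' and the C7a' methoxy group.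

Step 13
Reactants: 22 {2-[(2R,3R)-5-bromo-2-(4-methoxyphenyl)-2,3-dihydro-1-benzofuran-3-yl]-4-hydroxy-6-methoxyphenyl}(3,5-dimethoxyphenyl)methanone
Product: 23 {2-[(2R,3R)-5-bromo-2-(4-methoxyphenyl)-2,3-dihydro-1-benzofuran-3-yl]-4,6-dimethoxyphenyl}(3,5-dimethoxyphenyl)methanone
Conditions: MeI, K2CO3, acetone, reflux
Reagents that add atoms: iodomethane, CI
Why: Williamson methylation of the only free phenol; it protects the C6' oxygen for the organolithium step and leaves the C7a' oxygen as the one to be unmasked next.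

Step 14
Reactants: 23 {2-[(2R,3R)-5-bromo-2-(4-methoxyphenyl)-2,3-dihydro-1-benzofuran-3-yl]-4,6-dimethoxyphenyl}(3,5-dimethoxyphenyl)methanone
Product: 24 {2-[(2R,3R)-5-bromo-2-(4-methoxyphenyl)-2,3-dihydro-1-benzofuran-3-yl]-6-hydroxy-4-methoxyphenyl}(3,5-dimethoxyphenyl)methanone
Conditions: BCl3 (1.5 equiv), CH2Cl2, −78 → 0 °C; H2O
Reagents that add atoms: none
Why: Chelation-directed ether cleavage: BCl3 bridges the ketone oxygen and the ortho C7a' methoxy group in a six-membered chelate, so only that methyl ether is cleaved; none of the other four methoxy groups is ortho to a carbonyl.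

Step 15
Reactants: 24 {2-[(2R,3R)-5-bromo-2-(4-methoxyphenyl)-2,3-dihydro-1-benzofuran-3-yl]-6-hydroxy-4-methoxyphenyl}(3,5-dimethoxyphenyl)methanone
Product: 25 3-[(2R,3R)-5-bromo-2-(4-methoxyphenyl)-2,3-dihydro-1-benzofuran-3-yl]-2-[(3,5-dimethoxyphenyl)(hydroxy)methyl]-5-methoxyphenol (both carbinol epimers)
Conditions: NaBH4, THF/MeOH, 0 °C → rt
Reagents that add atoms: none
Why: Hydride reduction of the diaryl ketone; the new carbinol centre forms without control, which is immaterial because it becomes trigonal again in step 18.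

Step 16
Reactants: 25 3-[(2R,3R)-5-bromo-2-(4-methoxyphenyl)-2,3-dihydro-1-benzofuran-3-yl]-2-[(3,5-dimethoxyphenyl)(hydroxy)methyl]-5-methoxyphenol
Product: 26 3-[(2R,3R)-5-bromo-2-(4-methoxyphenyl)-2,3-dihydro-1-benzofuran-3-yl]-2-[(3,5-dimethoxyphenyl)(4-methylbenzenesulfonyl)methyl]-5-methoxyphenol (both epimers at the sulfonyl-bearing carbon)
Conditions: 4-MeC6H4SO2Na, HCO2H, THF/H2O, rt
Reagents that add atoms: sodium 4-methylbenzenesulfinate, Cc1ccc(cc1)S(=O)[O-].[Na+]
Why: Acid ionises the ortho-hydroxybenzhydrol (SN1 through the ortho-quinone methide or benzhydryl cation) and the sulfinate is bound through sulfur; the sulfone is a storable quinone methide precursor that eliminates under mild base, and its undefined centre is again lost in step 18.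

Step 17
Reactants: 27 4,7,7-trimethyl-6-thiabicyclo[3.2.1]octane (isothiocineole); 3 4-methoxybenzyl chloride
Product: 28 6-(4-methoxybenzyl)-4,7,7-trimethyl-6-thiabicyclo[3.2.1]octan-6-ium trifluoromethanesulfonate
Conditions: LiOTf, CH2Cl2/H2O, rt
Reagents that add atoms: lithium trifluoromethanesulfonate, [Li+].[O-]S(=O)(=O)C(F)(F)F
Why: S-alkylation of the sulfide by the benzylic chloride with exchange to the non-nucleophilic triflate; alkylation is expected on the less hindered sulfur lone pair, turned away from the three-carbon bridge, which fixes the sulfur centre.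

Step 18
Reactants: 26 3-[(2R,3R)-5-bromo-2-(4-methoxyphenyl)-2,3-dihydro-1-benzofuran-3-yl]-2-[(3,5-dimethoxyphenyl)(4-methylbenzenesulfonyl)methyl]-5-methoxyphenol; 28 6-(4-methoxybenzyl)-4,7,7-trimethyl-6-thiabicyclo[3.2.1]octan-6-ium trifluoromethanesulfonate
Product: 30 (2R,3R)-5-bromo-3-[(2R,3R)-3-(3,5-dimethoxyphenyl)-6-methoxy-2-(4-methoxyphenyl)-2,3-dihydro-1-benzofuran-4-yl]-2-(4-methoxyphenyl)-2,3-dihydro-1-benzofuran, via ortho-quinone methide 29 (not isolated)
Conditions: 28 (1.5 equiv, antipode giving 2'R,3'R), Cs2CO3 (3 equiv), MeCN, 0 °C → rt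
Reagents that add atoms: none
Why: Proposed new method: Cs2CO3 expels sulfinate from the phenoxide of 26 to give ortho-quinone methide 29 and deprotonates 28 to its benzylide; the ylide carbon adds to C3' and the phenoxide then displaces the sulfide at C2' with inversion (5-exo-tet), the anti approach giving the trans ring; the rigid bicyclic sulfide exposes one face of the benzylide, which should fix C2' and, through the favoured anti transition state, C3', overriding the weak bias of the remote ring G; the closest known reaction types are the (4+1) annulation of ortho-quinone methides from 2-(sulfonylalkyl)phenols with achiral sulfonium ylides to trans-2,3-dihydrobenzofurans and the reagent-controlled epoxidation of aldehydes by chiral benzylsulfonium ylides of this class.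

Step 19
Reactants: 30 (2R,3R)-5-bromo-3-[(2R,3R)-3-(3,5-dimethoxyphenyl)-6-methoxy-2-(4-methoxyphenyl)-2,3-dihydro-1-benzofuran-4-yl]-2-(4-methoxyphenyl)-2,3-dihydro-1-benzofuran
Product: 32 (2R,3R)-3-[(2R,3R)-3-(3,5-dimethoxyphenyl)-6-methoxy-2-(4-methoxyphenyl)-2,3-dihydro-1-benzofuran-4-yl]-2-(4-methoxyphenyl)-2,3-dihydro-1-benzofuran-5-carbaldehyde, via aryllithium 31 (not isolated)
Conditions: n-BuLi (1.1 equiv), THF, −78 °C; DMF; aq. NH4Cl
Reagents that add atoms: N,N-dimethylformamide, CN(C)C=O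
Why: Bromine–lithium exchange is faster than any deprotonation at −78 °C and the aryllithium is formylated by DMF (Bouveault formylation); no O–H is present at this stage.

Step 20
Reactants: 32 (2R,3R)-3-[(2R,3R)-3-(3,5-dimethoxyphenyl)-6-methoxy-2-(4-methoxyphenyl)-2,3-dihydro-1-benzofuran-4-yl]-2-(4-methoxyphenyl)-2,3-dihydro-1-benzofuran-5-carbaldehyde
Product: 33 (2R,3R)-3-[(2R,3R)-3-(3,5-dihydroxyphenyl)-6-hydroxy-2-(4-hydroxyphenyl)-2,3-dihydro-1-benzofuran-4-yl]-2-(4-hydroxyphenyl)-2,3-dihydro-1-benzofuran-5-carbaldehyde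
Conditions: BBr3 (excess), CH2Cl2, −78 °C → rt; H2O
Reagents that add atoms: none
Why: Lewis acid cleavage of the five aryl methyl ethers; the trans-2,3-diaryl-dihydrobenzofurans are the thermodynamic isomers, so any reversible ionisation at C2 or C2' should return the same configuration, and C3 and C3' cannot epimerise.

Compound list
1 | (5-bromo-2-hydroxyphenyl)acetic acid | OC(=O)Cc1cc(Br)ccc1O | starting material
2 | methyl (5-bromo-2-hydroxyphenyl)acetate | COC(=O)Cc1cc(Br)ccc1O | intermediate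
3 | 4-methoxybenzyl chloride | COc1ccc(CCl)cc1 | starting material
4 | methyl {5-bromo-2-[(4-methoxybenzyl)oxy]phenyl}acetate | COC(=O)Cc1cc(Br)ccc1OCc1ccc(OC)cc1 | intermediate
5 | methyl {5-bromo-2-[(4-methoxybenzyl)oxy]phenyl}(diazo)acetate | COC(=O)C(=[N+]=[N-])c1cc(Br)ccc1OCc1ccc(OC)cc1 | intermediate
6 | methyl (2R,3S)-5-bromo-2-(4-methoxyphenyl)-2,3-dihydro-1-benzofuran-3-carboxylate (cis) | Brc1ccc2c(c1)[C@H](C(=O)OC)[C@H](c1ccc(OC)cc1)O2 | intermediate
7 | methyl (2R,3R)-5-bromo-2-(4-methoxyphenyl)-2,3-dihydro-1-benzofuran-3-carboxylate (trans) | Brc1ccc2c(c1)[C@@H](C(=O)OC)[C@H](c1ccc(OC)cc1)O2 | intermediate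
8 | (2R,3R)-5-bromo-2-(4-methoxyphenyl)-2,3-dihydro-1-benzofuran-3-carbaldehyde | Brc1ccc2c(c1)[C@@H](C=O)[C@H](c1ccc(OC)cc1)O2 | intermediate (not isolated)
9 | (2R,3R)-5-bromo-3-ethynyl-2-(4-methoxyphenyl)-2,3-dihydro-1-benzofuran | Brc1ccc2c(c1)[C@@H](C#C)[C@H](c1ccc(OC)cc1)O2 | intermediate
10 | 3,5-dimethoxybenzoyl chloride | COc1cc(OC)cc(C(Cl)=O)c1 | starting material
11 | 3,5-dimethoxy-N-methoxy-N-methylbenzamide | COc1cc(OC)cc(c1)C(=O)N(C)OC | intermediate
12 | bromo{[(2R,3S)-5-bromo-2-(4-methoxyphenyl)-2,3-dihydro-1-benzofuran-3-yl]ethynyl}magnesium (same spatial arrangement as 9; the C3 descriptor changes by priority only) | Brc1ccc2c(c1)[C@@H](C#C[Mg]Br)[C@H](c1ccc(OC)cc1)O2 | intermediate (not isolated)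
13 | 3-[(2R,3R)-5-bromo-2-(4-methoxyphenyl)-2,3-dihydro-1-benzofuran-3-yl]-1-(3,5-dimethoxyphenyl)prop-2-yn-1-one | Brc1ccc2c(c1)[C@@H](C#CC(=O)c1cc(OC)cc(OC)c1)[C@H](c1ccc(OC)cc1)O2 | intermediate
14 | acetyl chloride | CC(Cl)=O | starting material
15 | 1,1-dichloroethene | C=C(Cl)Cl | starting material
16 | 4,4,4-trichlorobutan-2-one | CC(=O)CC(Cl)(Cl)Cl | intermediate (not isolated)
17 | 4,4-dichlorobut-3-en-2-one | CC(=O)C=C(Cl)Cl | intermediate
18 | 4,4-dimethoxybut-3-en-2-one | CC(=O)C=C(OC)OC | intermediate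
19 | 1,1-dimethoxy-3-(trimethylsilyloxy)buta-1,3-diene | C=C(O[Si](C)(C)C)C=C(OC)OC | intermediate
20 | {2-[(2R,3R)-5-bromo-2-(4-methoxyphenyl)-2,3-dihydro-1-benzofuran-3-yl]-6,6-dimethoxy-4-(trimethylsilyloxy)cyclohexa-1,4-dien-1-yl}(3,5-dimethoxyphenyl)methanone | Brc1ccc2c(c1)[C@@H](C1=C(C(=O)c3cc(OC)cc(OC)c3)C(OC)(OC)C=C(O[Si](C)(C)C)C1)[C@H](c1ccc(OC)cc1)O2 | intermediate (not isolated)
21 | {2-[(2R,3R)-5-bromo-2-(4-methoxyphenyl)-2,3-dihydro-1-benzofuran-3-yl]-6-methoxy-4-(trimethylsilyloxy)phenyl}(3,5-dimethoxyphenyl)methanone | Brc1ccc2c(c1)[C@@H](c1cc(O[Si](C)(C)C)cc(OC)c1C(=O)c1cc(OC)cc(OC)c1)[C@H](c1ccc(OC)cc1)O2 | intermediate (not isolated)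
22 | {2-[(2R,3R)-5-bromo-2-(4-methoxyphenyl)-2,3-dihydro-1-benzofuran-3-yl]-4-hydroxy-6-methoxyphenyl}(3,5-dimethoxyphenyl)methanone | Brc1ccc2c(c1)[C@@H](c1cc(O)cc(OC)c1C(=O)c1cc(OC)cc(OC)c1)[C@H](c1ccc(OC)cc1)O2 | intermediate
23 | {2-[(2R,3R)-5-bromo-2-(4-methoxyphenyl)-2,3-dihydro-1-benzofuran-3-yl]-4,6-dimethoxyphenyl}(3,5-dimethoxyphenyl)methanone | Brc1ccc2c(c1)[C@@H](c1cc(OC)cc(OC)c1C(=O)c1cc(OC)cc(OC)c1)[C@H](c1ccc(OC)cc1)O2 | intermediate
24 | {2-[(2R,3R)-5-bromo-2-(4-methoxyphenyl)-2,3-dihydro-1-benzofuran-3-yl]-6-hydroxy-4-methoxyphenyl}(3,5-dimethoxyphenyl)methanone | Brc1ccc2c(c1)[C@@H](c1cc(OC)cc(O)c1C(=O)c1cc(OC)cc(OC)c1)[C@H](c1ccc(OC)cc1)O2 | intermediate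
25 | 3-[(2R,3R)-5-bromo-2-(4-methoxyphenyl)-2,3-dihydro-1-benzofuran-3-yl]-2-[(3,5-dimethoxyphenyl)(hydroxy)methyl]-5-methoxyphenol (both carbinol epimers) | Brc1ccc2c(c1)[C@@H](c1cc(OC)cc(O)c1C(O)c1cc(OC)cc(OC)c1)[C@H](c1ccc(OC)cc1)O2 | intermediate
26 | 3-[(2R,3R)-5-bromo-2-(4-methoxyphenyl)-2,3-dihydro-1-benzofuran-3-yl]-2-[(3,5-dimethoxyphenyl)(4-methylbenzenesulfonyl)methyl]-5-methoxyphenol (both epimers at the sulfonyl-bearing carbon) | Brc1ccc2c(c1)[C@@H](c1cc(OC)cc(O)c1C(c1cc(OC)cc(OC)c1)S(=O)(=O)c1ccc(C)cc1)[C@H](c1ccc(OC)cc1)O2 | intermediate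
27 | 4,7,7-trimethyl-6-thiabicyclo[3.2.1]octane (isothiocineole, one enantiomer; configuration of 27 and its salt 28 not encoded in the SMILES) | CC1CCC2CC1SC2(C)C | starting material
28 | 6-(4-methoxybenzyl)-4,7,7-trimethyl-6-thiabicyclo[3.2.1]octan-6-ium trifluoromethanesulfonate (benzyl group on the sulfur face turned away from the three-carbon bridge) | COc1ccc(C[S+]2C3CC(CCC3C)C2(C)C)cc1.[O-]S(=O)(=O)C(F)(F)F | intermediate
29 | 5-[(2R,3R)-5-bromo-2-(4-methoxyphenyl)-2,3-dihydro-1-benzofuran-3-yl]-6-[(3,5-dimethoxyphenyl)methylidene]-3-methoxycyclohexa-2,4-dien-1-one (alkene geometry not defined) | Brc1ccc2c(c1)[C@@H](C1=CC(OC)=CC(=O)C1=Cc1cc(OC)cc(OC)c1)[C@H](c1ccc(OC)cc1)O2 | intermediate (not isolated)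
30 | (2R,3R)-5-bromo-3-[(2R,3R)-3-(3,5-dimethoxyphenyl)-6-methoxy-2-(4-methoxyphenyl)-2,3-dihydro-1-benzofuran-4-yl]-2-(4-methoxyphenyl)-2,3-dihydro-1-benzofuran | Brc1ccc2c(c1)[C@@H](c1cc(OC)cc3c1[C@@H](c1cc(OC)cc(OC)c1)[C@H](c1ccc(OC)cc1)O3)[C@H](c1ccc(OC)cc1)O2 | intermediate
31 | {(2R,3R)-3-[(2R,3R)-3-(3,5-dimethoxyphenyl)-6-methoxy-2-(4-methoxyphenyl)-2,3-dihydro-1-benzofuran-4-yl]-2-(4-methoxyphenyl)-2,3-dihydro-1-benzofuran-5-yl}lithium | [Li]c1ccc2c(c1)[C@@H](c1cc(OC)cc3c1[C@@H](c1cc(OC)cc(OC)c1)[C@H](c1ccc(OC)cc1)O3)[C@H](c1ccc(OC)cc1)O2 | intermediate (not isolated)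
32 | (2R,3R)-3-[(2R,3R)-3-(3,5-dimethoxyphenyl)-6-methoxy-2-(4-methoxyphenyl)-2,3-dihydro-1-benzofuran-4-yl]-2-(4-methoxyphenyl)-2,3-dihydro-1-benzofuran-5-carbaldehyde | O=Cc1ccc2c(c1)[C@@H](c1cc(OC)cc3c1[C@@H](c1cc(OC)cc(OC)c1)[C@H](c1ccc(OC)cc1)O3)[C@H](c1ccc(OC)cc1)O2 | intermediate
33 | (2R,3R)-3-[(2R,3R)-3-(3,5-dihydroxyphenyl)-6-hydroxy-2-(4-hydroxyphenyl)-2,3-dihydro-1-benzofuran-4-yl]-2-(4-hydroxyphenyl)-2,3-dihydro-1-benzofuran-5-carbaldehyde | O=Cc1ccc2c(c1)[C@@H](c1cc(O)cc3c1[C@@H](c1cc(O)cc(O)c1)[C@H](c1ccc(O)cc1)O3)[C@H](c1ccc(O)cc1)O2 | target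

Total step count: 20. Longest linear sequence: 15 steps (steps 1–6, 8, 12–16, 18–20).

Steps most likely to fail

Step 18. The chiral ylide may select the faces of the quinone methide carbon C3' poorly or in a sense mismatched with ring G, and the sulfonium salt may be lost by SN1 solvolysis or the quinone methide by hydration and dimerisation before they meet. The fallback sets out from hydroxy ketone 24 and comes back at 30, using only known reaction types without reagent control. O-Alkylation of 24 with 3 (K2CO3, DMF) would give {2-[(2R,3R)-5-bromo-2-(4-methoxyphenyl)-2,3-dihydro-1-benzofuran-3-yl]-4-methoxy-6-[(4-methoxybenzyl)oxy]phenyl}(3,5-dimethoxyphenyl)methanone F1. The phosphazene base P4-t-Bu in THF would close the benzylic ether carbanion onto the ketone to the 3-hydroxy-2,3-dihydrobenzofuran F2, and TsOH in toluene would dehydrate it to the 2',3'-diarylbenzofuran F3. Ionic hydrogenation (Et3SiH, CF3CO2H, CH2Cl2) would then give the trans-dihydrobenzofuran 30 together with its (2'S,3'S) epimer F4, to be separated by chromatography.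

Step 6. The ester may be over-reduced to the primary alcohol, and under the carbonate base the enolisable aldehyde may open and reclose ring G, eroding the C2 configuration. The fallback sets out from ester 7 and comes back at alkyne 9 without passing through an aldehyde. LiOH in THF/H2O would give the carboxylic acid F5. Photoredox decarboxylative alkynylation (Ir[dF(CF3)ppy]2(dtbbpy)PF6, CsO2CPh, blue light, 1-[(triisopropylsilyl)ethynyl]-1,2-benziodoxol-3(1H)-one) would trap the C3 radical anti to ring B and give the trans silyl alkyne F6. Bu4NF in THF would then release 9.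

Step 20. The fivefold demethylation is slow and may be overtaken by Friedel–Crafts condensation of the Lewis acid–activated formyl group with the electron-rich resorcinol rings, alongside ring opening at the benzylic C2–O1 and C2'–O1' bonds. The fallback sets out from bromide 30 and comes back at target 33, so that the aldehyde never meets the boron halide. BBr3 in CH2Cl2 would give the pentaphenol bromide F7, and t-BuMe2SiCl with imidazole in DMF the pentakis(silyl ether) F8. n-BuLi then DMF at −78 °C would give the silylated aldehyde F9, and HF·pyridine in THF would release 33.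

Further compounds
F1 | step 18 | {2-[(2R,3R)-5-bromo-2-(4-methoxyphenyl)-2,3-dihydro-1-benzofuran-3-yl]-4-methoxy-6-[(4-methoxybenzyl)oxy]phenyl}(3,5-dimethoxyphenyl)methanone | Brc1ccc2c(c1)[C@@H](c1cc(OC)cc(OCc3ccc(OC)cc3)c1C(=O)c1cc(OC)cc(OC)c1)[C@H](c1ccc(OC)cc1)O2
F2 | step 18 | 4-[(2R,3R)-5-bromo-2-(4-methoxyphenyl)-2,3-dihydro-1-benzofuran-3-yl]-3-(3,5-dimethoxyphenyl)-6-methoxy-2-(4-methoxyphenyl)-2,3-dihydro-1-benzofuran-3-ol (mixture at C2' and C3') | Brc1ccc2c(c1)[C@@H](c1cc(OC)cc3c1C(O)(c1cc(OC)cc(OC)c1)C(c1ccc(OC)cc1)O3)[C@H](c1ccc(OC)cc1)O2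
F3 | step 18 | (2R,3R)-5-bromo-3-[3-(3,5-dimethoxyphenyl)-6-methoxy-2-(4-methoxyphenyl)-1-benzofuran-4-yl]-2-(4-methoxyphenyl)-2,3-dihydro-1-benzofuran | Brc1ccc2c(c1)[C@@H](c1cc(OC)cc3oc(-c4ccc(OC)cc4)c(-c4cc(OC)cc(OC)c4)c13)[C@H](c1ccc(OC)cc1)O2
F4 | step 18 | (2R,3R)-5-bromo-3-[(2S,3S)-3-(3,5-dimethoxyphenyl)-6-methoxy-2-(4-methoxyphenyl)-2,3-dihydro-1-benzofuran-4-yl]-2-(4-methoxyphenyl)-2,3-dihydro-1-benzofuran | Brc1ccc2c(c1)[C@@H](c1cc(OC)cc3c1[C@H](c1cc(OC)cc(OC)c1)[C@@H](c1ccc(OC)cc1)O3)[C@H](c1ccc(OC)cc1)O2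
F5 | step 6 | (2R,3R)-5-bromo-2-(4-methoxyphenyl)-2,3-dihydro-1-benzofuran-3-carboxylic acid | Brc1ccc2c(c1)[C@@H](C(O)=O)[C@H](c1ccc(OC)cc1)O2
F6 | step 6 | {[(2R,3S)-5-bromo-2-(4-methoxyphenyl)-2,3-dihydro-1-benzofuran-3-yl]ethynyl}tri(propan-2-yl)silane (trans; the C3 descriptor changes by priority only) | Brc1ccc2c(c1)[C@@H](C#C[Si](C(C)C)(C(C)C)C(C)C)[C@H](c1ccc(OC)cc1)O2
F7 | step 20 | 5-[(2R,3R)-4-[(2R,3R)-5-bromo-2-(4-hydroxyphenyl)-2,3-dihydro-1-benzofuran-3-yl]-6-hydroxy-2-(4-hydroxyphenyl)-2,3-dihydro-1-benzofuran-3-yl]benzene-1,3-diol | Brc1ccc2c(c1)[C@@H](c1cc(O)cc3c1[C@@H](c1cc(O)cc(O)c1)[C@H](c1ccc(O)cc1)O3)[C@H](c1ccc(O)cc1)O2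
F8 | step 20 | pentakis(tert-butyldimethylsilyl) ether of F7 | Brc1ccc2c(c1)[C@@H](c1cc(O[Si](C)(C)C(C)(C)C)cc3c1[C@@H](c1cc(O[Si](C)(C)C(C)(C)C)cc(O[Si](C)(C)C(C)(C)C)c1)[C@H](c1ccc(O[Si](C)(C)C(C)(C)C)cc1)O3)[C@H](c1ccc(O[Si](C)(C)C(C)(C)C)cc1)O2
F9 | step 20 | pentakis(tert-butyldimethylsilyl) ether of 33 | O=Cc1ccc2c(c1)[C@@H](c1cc(O[Si](C)(C)C(C)(C)C)cc3c1[C@@H](c1cc(O[Si](C)(C)C(C)(C)C)cc(O[Si](C)(C)C(C)(C)C)c1)[C@H](c1ccc(O[Si](C)(C)C(C)(C)C)cc1)O3)[C@H](c1ccc(O[Si](C)(C)C(C)(C)C)cc1)O2
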